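**Plan**

- Feature: the ester carbonyl C1 lies between an unbranched, unfunctionalised C24 alkyl chain (C2–C25) and the oxygen on the primary carbon of the 4-hydroxyphenethyl group, whose benzene ring carries only the para hydroxyl. C1 can therefore be brought in as carbon monoxide.
- Retrosynthesis: C1–C2 and C1–O are cut together (alkene + CO + alcohol), then C5–C6 of the acyl chain is cut (C4 Grignard reagent + C20 bromide).
- Forward: 1-bromoicosane 1 and but-3-enylmagnesium bromide 2 are coupled to tetracos-1-ene 3. Then 3, carbon monoxide 4 and unprotected tyrosol 5 are joined in one palladium-catalysed hydroalkoxycarbonylation to the target 6.
- The chain is assembled as C20 + C4, then + C1 + aryl-ethanol. No ring is formed at any stage; the benzene ring is bought with 5.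
- The target has no stereocentre and no double-bond geometry, so nothing stereochemical has to be set. The selectivities needed are linear over branched acyl and aliphatic over phenolic oxygen.

Key step: step 2

**Remarks**

- Assumption: 1-bromoicosane, but-3-enylmagnesium bromide (as its commercial THF solution), carbon monoxide and tyrosol are purchased.
- Locants C1–C25 refer to the acyl chain of the target, C1 being the ester carbonyl.
- The alkene is built from homologue-pure C20 and C4 pieces rather than bought, because technical long-chain 1-alkenes can carry neighbouring chain lengths that would end up as inseparable ester homologues.
- The target should be a waxy solid. It should be freed from catalyst residues by filtration through silica, from excess tyrosol by aqueous washing and from traces of branched ester by crystallisation.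

**Route**

Step 1
Reactants: 1 1-bromoicosane; 2 but-3-enylmagnesium bromide
Product: 3 tetracos-1-ene
Conditions: Li2CuCl4 (3 mol%), THF/NMP, 0 °C to rt; aq. NH4Cl
Reagents that add atoms: none
Why: Copper-catalysed Kochi cross-coupling of a primary alkyl bromide with a primary alkyl Grignard reagent should join C20 and C4 cleanly, since the organocopper species formed from Li2CuCl4 displaces bromide far faster than the Grignard reagent does alone and the remote terminal alkene is a spectator.

Step 2
Reactants: 3 tetracos-1-ene; 4 carbon monoxide; 5 tyrosol
Product: 6 2-(4-hydroxyphenyl)ethyl pentacosanoate
Conditions: Pd(OAc)2 (1 mol%), 1,2-bis(di-tert-butylphosphinomethyl)benzene (4 mol%), MeSO3H (10 mol%), CO (30 bar), 5 (2 equiv), toluene/1,4-dioxane, 100 °C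
Reagents that add atoms: none
Why: Pd(OAc)2, the diphosphine and MeSO3H should give a cationic diphosphine hydride of divalent palladium that adds to the double bond of 3; carbon monoxide 4 then inserts into the primary alkyl–palladium bond and the primary hydroxyl of 5 cleaves the acyl complex, which forms C1–C2 and C1–O and returns the hydride. The closest known reaction type is the hydroalkoxycarbonylation (hydroesterification) of 1-alkenes with palladium, a bulky chelating diphosphine and a sulfonic acid, the system also used for isomerising alkoxycarbonylation of long-chain alkenes; here the alcohol is used in twofold excess in a solvent rather than as the medium. No ring is formed and no stereocentre is created, and the addition is fully atom-economic. Linear over branched selectivity should follow from reversible hydropalladation together with the four tert-butyl groups, which let only the unhindered terminal acyl complex undergo alcoholysis, so internal alkenes formed by chain walking are drawn back to the linear ester. Aliphatic over phenolic selectivity should follow from the acid, which keeps the phenol un-ionised so that its oxygen competes poorly with the primary hydroxyl for the acyl complex. The excess of 5 disfavours a second acylation, and the low acid loading should leave the electron-rich ring unalkylated.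

**Compound list**

1 | 1-bromoicosane | CCCCCCCCCCCCCCCCCCCCBr | starting material
2 | but-3-enylmagnesium bromide (THF solution) | C=CCC[Mg]Br | starting material
3 | tetracos-1-ene | CCCCCCCCCCCCCCCCCCCCCCC=C | intermediate
4 | carbon monoxide | [C-]#[O+] | starting material
5 | tyrosol, 4-(2-hydroxyethyl)phenol | OCCc1ccc(O)cc1 | starting material
6 | 2-(4-hydroxyphenyl)ethyl pentacosanoate | CCCCCCCCCCCCCCCCCCCCCCCCC(=O)OCCc1ccc(O)cc1 | target

**Count**

Total step count: 2. Longest linear sequence: 2 steps (1 → 3 → 6).

**Steps most likely to fail**

The route has only two steps, so both are ranked, the riskier first.

1. Step 2. Alcoholysis of the acyl–palladium complex by a solid, only moderately soluble alcohol at low concentration may be slow. The catalyst would then rest, deposit palladium metal and stall the conversion. A lesser concern is partial acylation of the phenolic oxygen. Fallback: setting out from tetracos-1-ene 3, the carbonylation would be run with 4 in methanol as solvent with the same Pd(OAc)2/diphosphine/MeSO3H system (CO 20 bar, 90 °C). This is the best-documented form of the catalysis for long-chain alkenes and should give methyl pentacosanoate F1. The aryl-ethanol would then be attached in a separate acyl transfer: F1 and tyrosol 5 with immobilised Candida antarctica lipase B in toluene at about 65 °C, with methanol removed under reduced pressure. The enzyme is known to acylate only the primary hydroxyl of phenolic alcohols, so this should return to the route at the target 6.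

2. Step 1. Halogen–magnesium exchange, homocoupling at copper and β-hydride elimination may compete with the cross-coupling. These would leave incomplete conversion and hydrocarbon by-products of the same polarity as the alkene. Fallback: setting out from 1-bromoicosane 1, quaternisation with PPh3 in refluxing toluene should give icosyl(triphenyl)phosphonium bromide F2. Deprotonation with NaN(SiMe3)2 in THF would give icosylidene(triphenyl)phosphorane F3 (not isolated), and a Wittig reaction with butanal should give (Z)-tetracos-4-ene F4. This internal alkene would be submitted with 4 and 5 to the conditions of step 2. Reversible hydropalladation should walk the double bond to the chain end before carbonylation, so the fallback comes back to the route at the target 6, at the price of a slower key step.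

Further compounds
F1 | step 2 | methyl pentacosanoate | CCCCCCCCCCCCCCCCCCCCCCCCC(=O)OC
F2 | step 1 | icosyl(triphenyl)phosphonium bromide | CCCCCCCCCCCCCCCCCCCC[P+](c1ccccc1)(c1ccccc1)c1ccccc1.[Br-]
F3 | step 1 | icosylidene(triphenyl)phosphorane | CCCCCCCCCCCCCCCCCCCC=P(c1ccccc1)(c1ccccc1)c1ccccc1
F4 | step 1 | (Z)-tetracos-4-ene | CCC/C=C\CCCCCCCCCCCCCCCCCCC
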